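**Plan**
Retrosynthetic cuts: C11=C12 (Horner–Wadsworth–Emmons union of a C15 enynal with a C15 phosphonate ester), C8–C9 (Pd-catalysed addition of the ring alkyne across ethyl but-2-ynoate), C12'=C11' inside the phosphonate (C10 dialdehyde + C5 phosphonate), and C3–C4 of ring A.
Enabling feature (carotenoid numbering): in ring A the C3 carbinol is homoallylic to the tetrasubstituted C5=C6 alkene (C1 gem-dimethyl, C5 methyl, C6 alkynyl). This is the retron of an aldehyde–alkene closure at C3–C4 in which H leaves from C6, so a C6 stereocentre in an acyclic precursor disappears and a racemate can converge.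
Forward order: prenyl senecioate, Ireland–Claisen acid, δ-lactone, alkyne, racemic acyclic enynal; ring A (the only ring) is then closed, the chain is attached at C8–C9 and joined at C11=C12, and C8' is adjusted last.
Stereochemistry: C3 (R) comes from the chiral Brønsted acid in the ring closure; 9E from syn carbopalladation; the other E alkenes from E-selective phosphonate olefinations and all-E building blocks.

Key step: step 7

Remarks: positions are quoted in carotenoid numbering (ring C1–C6, chain C7 to C8'). All intermediates from the Claisen rearrangement to the ring closure are racemic at C6 and are drawn without a descriptor. The alkyne is carried without a silyl group because no step before the chain extension needs one. The sense of induction of the acid in step 7 cannot be predicted with certainty; the antipode of the catalyst that gives the 3R alcohol is the one to use.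

**Route**

Step 1
Reactants: 1 3-methylbut-2-en-1-ol (prenol); 2 3-methylbut-2-enoyl chloride
Product: 3 3-methylbut-2-en-1-yl 3-methylbut-2-enoate
Conditions: pyridine, 4-(dimethylamino)pyridine (cat.), CH2Cl2, 0 °C to rt
Reagents that add atoms: none
Why: Acylation of a primary allylic alcohol by an acid chloride under nucleophilic catalysis; any deconjugated ester formed through a vinylketene is harmless because both isomers give the same dienolate in step 2.

Step 2
Reactants: 3 3-methylbut-2-en-1-yl 3-methylbut-2-enoate
Product: 6 rac-3,3-dimethyl-2-(prop-1-en-2-yl)pent-4-enoic acid, via silyl ketene acetal 4 (not isolated), via trimethylsilyl ester 5 (not isolated)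
Conditions: LiN(i-Pr)2, THF, −78 °C; Me3SiCl, −78 °C to 50 °C; then dilute aqueous HCl
Reagents that add atoms: none
Why: Ireland–Claisen rearrangement in its deconjugative form (as used for lavandulic acid): γ-deprotonation gives the dienolate, O-silylation the dienyl ketene acetal, and the chair [3,3] shift joins the α-carbon to the dimethyl-substituted prenyl terminus, creating the quaternary C1 next to C6, the only stereocentre, which is formed racemic and is erased in step 7.

Step 3
Reactants: 6 rac-3,3-dimethyl-2-(prop-1-en-2-yl)pent-4-enoic acid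
Product: 9 rac-4,4-dimethyl-3-(prop-1-en-2-yl)oxan-2-one, via bis-boryl adduct 7 (not isolated), via hydroxy acid 8 (not isolated)
Conditions: Sia2BH (disiamylborane, 2.3 equiv, made from BH3·SMe2 and 2-methylbut-2-ene), THF, 0 °C to rt; NaOH, H2O2, 0 °C; HCl to pH 2, then p-toluenesulfonic acid (cat.), CH2Cl2, rt
Reagents that add atoms: hydrogen peroxide, OO
Why: Brown hydroboration–oxidation followed by lactonisation: the first equivalent of the hindered dialkylborane turns the acid into an acyloxyborane, the second should add anti-Markovnikov to the monosubstituted vinyl group in preference to the 1,1-disubstituted isopropenyl group (shielded by the quaternary carbon and deactivated by the neighbouring acyl carbon), and the δ-hydroxy acid released on acidification closes to the lactone, helped by the gem-dimethyl group.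

Step 4
Reactants: 9 rac-4,4-dimethyl-3-(prop-1-en-2-yl)oxan-2-one
Product: 10 4,4-dimethyl-3-(prop-1-en-2-yl)oxan-2-ol (racemic anomer mixture)
Conditions: i-Bu2AlH (1.1 equiv), CH2Cl2, −78 °C
Reagents that add atoms: none
Why: Partial reduction of a δ-lactone to the lactol, the tetrahedral aluminium acetal being stable at −78 °C until work-up.

Step 5
Reactants: 10 4,4-dimethyl-3-(prop-1-en-2-yl)oxan-2-ol
Product: 12 rac-3,3-dimethyl-4-(prop-1-en-2-yl)hex-5-yn-1-ol, via open-chain hydroxy aldehyde 11 (not isolated)
Conditions: dimethyl (1-diazo-2-oxopropyl)phosphonate, K2CO3, MeOH, 0 °C to rt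
Reagents that add atoms: dimethyl (1-diazo-2-oxopropyl)phosphonate, CC(=O)C(=[N+]=[N-])P(=O)(OC)OC
Why: Seyferth–Gilbert homologation in the Ohira–Bestmann variant, acting on the open hydroxy aldehyde form of the lactol; migration of the isopropenyl double bond into conjugation is not expected because the resulting tetrasubstituted enal next to the quaternary carbon would be strained, and epimerisation is irrelevant in a racemate.

Step 6
Reactants: 12 rac-3,3-dimethyl-4-(prop-1-en-2-yl)hex-5-yn-1-ol
Product: 13 rac-3,3-dimethyl-4-(prop-1-en-2-yl)hex-5-ynal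
Conditions: Dess–Martin periodinane, NaHCO3, CH2Cl2, 0 °C to rt
Reagents that add atoms: none
Why: Dess–Martin oxidation of a primary alcohol under buffered conditions, so that the aldehyde never meets an acid able to start a racemic cyclisation; the aldehyde can neither epimerise nor conjugate (α-CH2 next to a quaternary carbon).

Step 7
Reactants: 13 rac-3,3-dimethyl-4-(prop-1-en-2-yl)hex-5-ynal
Product: 14 (1R)-4-ethynyl-3,5,5-trimethylcyclohex-3-en-1-ol
Conditions: chiral imidodiphosphorimidate HN[P(=NSO2CF3)(O2R*)]2 (O2R* = 3,3'-bis[3,5-bis(trifluoromethyl)phenyl]-1,1'-binaphthalene-2,2'-diolate, single antipode, 3 mol%), methylcyclohexane, 5 Å molecular sieves, −20 °C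
Reagents that add atoms: none
Why: Proposed new method: the confined acid activates the aldehyde of 13 inside its chiral cavity, the isopropenyl CH2 (C4) adds to the carbonyl carbon C3 through a chair to give a tertiary C5 cation held by the catalyst anion, and that anion removes the propargylic C6 proton, so the stereocentre of 13 is erased and both of its enantiomers are funnelled into 14; the closest known chemistry is the catalytic asymmetric carbonyl–ene and Prins cyclisation of alkenyl aldehydes with confined imidodiphosphate-type Brønsted acids, which has not been shown on a racemate that converges in this way. Ring A closes in a six-membered chair that is 6-endo-trig with respect to the alkene (C4 and C5 both become ring atoms), while the carbonyl is exocyclic and its oxygen stays outside the ring as the new hydroxyl. The C3 stereocentre is set by the catalyst alone through its choice of aldehyde face, and the slim, rod-like ethynyl group at C6 gives the substrate so little bias of its own that both enantiomers should follow the catalyst. Chemoselectivity comes from the 1,1-disubstituted alkene being a far better nucleophile than the terminal alkyne, which could reach C3 only through a strained cyclic or a primary vinyl cation, and the gem-dimethyl group at C1 favours the folded conformer. The step needs proton loss from C6 and not from C4 or the C5 methyl group: the C6–H bond is propargylic and its loss gives the only tetrasubstituted, enyne-conjugated alkene, and since the strong acid can reprotonate the other alkene isomers to the same C5 cation they should drain to this most stable product.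

Step 8
Reactants: 14 (1R)-4-ethynyl-3,5,5-trimethylcyclohex-3-en-1-ol; 15 ethyl but-2-ynoate
Product: 16 ethyl (2E)-5-[(4R)-4-hydroxy-2,6,6-trimethylcyclohex-1-en-1-yl]-3-methylpent-2-en-4-ynoate
Conditions: Pd(OAc)2 (3 mol%), tris(2,6-dimethoxyphenyl)phosphine (3 mol%), toluene, rt
Reagents that add atoms: none
Why: Palladium-catalysed cross-addition of a terminal donor alkyne to an alkynoate acceptor (hydroalkynylation): syn carbopalladation of the ynoate by the alkynylpalladium species and protonolysis place the ring alkynyl group and H cis, hence the alkyne trans to the ester (9E), and the free hydroxyl is tolerated.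

Step 9
Reactants: 16 ethyl (2E)-5-[(4R)-4-hydroxy-2,6,6-trimethylcyclohex-1-en-1-yl]-3-methylpent-2-en-4-ynoate
Product: 17 (2E)-5-[(4R)-4-hydroxy-2,6,6-trimethylcyclohex-1-en-1-yl]-3-methylpent-2-en-4-yn-1-ol
Conditions: i-Bu2AlH (3.3 equiv), CH2Cl2, −78 °C
Reagents that add atoms: none
Why: 1,2-Reduction of a conjugated ester to the allylic alcohol by i-Bu2AlH (one equivalent is taken up by the ring hydroxyl), leaving the enyne and the C9=C10 geometry untouched.

Step 10
Reactants: 17 (2E)-5-[(4R)-4-hydroxy-2,6,6-trimethylcyclohex-1-en-1-yl]-3-methylpent-2-en-4-yn-1-ol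
Product: 18 (2E)-5-[(4R)-4-hydroxy-2,6,6-trimethylcyclohex-1-en-1-yl]-3-methylpent-2-en-4-ynal
Conditions: MnO2 (activated, excess), CH2Cl2, rt, dark
Reagents that add atoms: none
Why: MnO2 oxidation is selective for the allylic primary alcohol; the ring carbinol is only homoallylic and should survive, and the neutral heterogeneous conditions keep the 9E geometry.

Step 11
Reactants: 19 ethyl (2E)-4-bromo-2-methylbut-2-enoate
Product: 20 ethyl (2E)-4-(diethoxyphosphoryl)-2-methylbut-2-enoate
Conditions: P(OEt)3, neat, 120 °C, bromoethane distilled off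
Reagents that add atoms: triethyl phosphite, CCOP(OCC)OCC
Why: Michaelis–Arbuzov reaction of a primary allylic bromide; attack at CH2 leaves the E trisubstituted alkene unchanged.

Step 12
Reactants: 20 ethyl (2E)-4-(diethoxyphosphoryl)-2-methylbut-2-enoate; 21 (2E,4E,6E)-2,7-dimethylocta-2,4,6-trienedial
Product: 22 ethyl (2E,4E,6E,8E,10E)-2,6,11-trimethyl-12-oxododeca-2,4,6,8,10-pentaenoate
Conditions: NaH, THF, 0 °C; then added slowly to 21 (2.5 equiv), THF, −20 to 0 °C
Reagents that add atoms: none
Why: Horner–Wadsworth–Emmons olefination through the carbon next to phosphorus of the vinylogous phosphonate anion; the excess of the symmetrical dialdehyde should hold the reaction at the mono-adduct, and the stabilised anion should give the E C12'=C11' bond.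

Step 13
Reactants: 22 ethyl (2E,4E,6E,8E,10E)-2,6,11-trimethyl-12-oxododeca-2,4,6,8,10-pentaenoate
Product: 23 ethyl (2E,4E,6E,8E,10E)-12-hydroxy-2,6,11-trimethyldodeca-2,4,6,8,10-pentaenoate
Conditions: NaBH4, EtOH/THF, −10 °C
Reagents that add atoms: none
Why: Chemoselective borohydride 1,2-reduction of the aldehyde in the presence of the much less electrophilic conjugated ester.

Step 14
Reactants: 23 ethyl (2E,4E,6E,8E,10E)-12-hydroxy-2,6,11-trimethyldodeca-2,4,6,8,10-pentaenoate
Product: 24 ethyl (2E,4E,6E,8E,10E)-12-bromo-2,6,11-trimethyldodeca-2,4,6,8,10-pentaenoate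
Conditions: PBr3 (0.4 equiv), pyridine (cat.), Et2O, −10 °C, dark; used crude
Reagents that add atoms: phosphorus tribromide, BrP(Br)Br
Why: Conversion of a primary polyenylic alcohol into the bromide with PBr3 at low temperature, as is usual for polyene carbinols; the terminal bromide is favoured because it keeps the pentaene conjugated with the ester.

Step 15
Reactants: 24 ethyl (2E,4E,6E,8E,10E)-12-bromo-2,6,11-trimethyldodeca-2,4,6,8,10-pentaenoate
Product: 25 ethyl (2E,4E,6E,8E,10E)-12-(diethoxyphosphoryl)-2,6,11-trimethyldodeca-2,4,6,8,10-pentaenoate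
Conditions: P(OEt)3, toluene, 80 °C
Reagents that add atoms: triethyl phosphite, CCOP(OCC)OCC
Why: Michaelis–Arbuzov reaction of the allylic bromide, giving the terminal, fully conjugated phosphonate.

Step 16
Reactants: 18 (2E)-5-[(4R)-4-hydroxy-2,6,6-trimethylcyclohex-1-en-1-yl]-3-methylpent-2-en-4-ynal; 25 ethyl (2E,4E,6E,8E,10E)-12-(diethoxyphosphoryl)-2,6,11-trimethyldodeca-2,4,6,8,10-pentaenoate
Product: 26 ethyl (3R)-3-hydroxy-7,8-didehydro-8'-apo-β-caroten-8'-oate (all-E)
Conditions: NaN(SiMe3)2 (on 25), THF, −78 °C; then 18, −78 to 0 °C, dark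
Reagents that add atoms: none
Why: Horner–Wadsworth–Emmons olefination in which the enynal is the electrophile and is never deprotonated, so its 9E geometry should be kept, while the stabilised polyenyl phosphonate anion should give the E C11=C12 bond as in retinoid and carotenoid practice.

Step 17
Reactants: 26 ethyl (3R)-3-hydroxy-7,8-didehydro-8'-apo-β-caroten-8'-oate
Product: 27 (3R)-7,8-didehydro-8'-apo-β-carotene-3,8'-diol (all-E)
Conditions: i-Bu2AlH (3.3 equiv), CH2Cl2, −78 °C, dark
Reagents that add atoms: none
Why: 1,2-Reduction of the conjugated ester to the primary polyenylic alcohol by i-Bu2AlH at low temperature.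

Step 18
Reactants: 27 (3R)-7,8-didehydro-8'-apo-β-carotene-3,8'-diol
Product: 28 (3R)-3-hydroxy-7,8-didehydro-8'-apo-β-caroten-8'-al (all-E), the target
Conditions: MnO2 (activated, excess), CH2Cl2, rt, dark
Reagents that add atoms: none
Why: MnO2 oxidation of the polyenylic primary alcohol to the conjugated aldehyde; the homoallylic ring alcohol should not react.

**Compound list**
1 | 3-methylbut-2-en-1-ol (prenol) | CC(C)=CCO | starting material
2 | 3-methylbut-2-enoyl chloride | CC(C)=CC(=O)Cl | starting material
3 | 3-methylbut-2-en-1-yl 3-methylbut-2-enoate | CC(C)=CCOC(=O)C=C(C)C | intermediate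
4 | trimethyl({3-methyl-1-[(3-methylbut-2-en-1-yl)oxy]buta-1,3-dien-1-yl}oxy)silane (silyl ketene acetal, geometry not controlled and without consequence; not isolated) | C=C(C)C=C(OCC=C(C)C)O[Si](C)(C)C | intermediate
5 | trimethylsilyl 3,3-dimethyl-2-(prop-1-en-2-yl)pent-4-enoate (racemic; not isolated) | C=CC(C)(C)C(C(C)=C)C(=O)O[Si](C)(C)C | intermediate
6 | rac-3,3-dimethyl-2-(prop-1-en-2-yl)pent-4-enoic acid | C=CC(C)(C)C(C(C)=C)C(=O)O | intermediate
7 | bis(3-methylbutan-2-yl)boranyl 5-[bis(3-methylbutan-2-yl)boranyl]-3,3-dimethyl-2-(prop-1-en-2-yl)pentanoate (bis-boryl adduct; not isolated) | CC(C)C(C)B(OC(=O)C(C(C)=C)C(C)(C)CCB(C(C)C(C)C)C(C)C(C)C)C(C)C(C)C | intermediate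
8 | rac-5-hydroxy-3,3-dimethyl-2-(prop-1-en-2-yl)pentanoic acid (not isolated) | OCCC(C)(C)C(C(C)=C)C(=O)O | intermediate
9 | rac-4,4-dimethyl-3-(prop-1-en-2-yl)oxan-2-one | C=C(C)C1C(=O)OCCC1(C)C | intermediate
10 | 4,4-dimethyl-3-(prop-1-en-2-yl)oxan-2-ol (racemic anomer mixture) | C=C(C)C1C(O)OCCC1(C)C | intermediate
11 | rac-5-hydroxy-3,3-dimethyl-2-(prop-1-en-2-yl)pentanal (open form of 10; not isolated) | C=C(C)C(C=O)C(C)(C)CCO | intermediate
12 | rac-3,3-dimethyl-4-(prop-1-en-2-yl)hex-5-yn-1-ol | C=C(C)C(C#C)C(C)(C)CCO | intermediate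
13 | rac-3,3-dimethyl-4-(prop-1-en-2-yl)hex-5-ynal | C=C(C)C(C#C)C(C)(C)CC=O | intermediate
14 | (1R)-4-ethynyl-3,5,5-trimethylcyclohex-3-en-1-ol | CC1=C(C#C)C(C)(C)C[C@H](O)C1 | intermediate
15 | ethyl but-2-ynoate | CC#CC(=O)OCC | starting material
16 | ethyl (2E)-5-[(4R)-4-hydroxy-2,6,6-trimethylcyclohex-1-en-1-yl]-3-methylpent-2-en-4-ynoate | CC1=C(C#C/C(C)=C/C(=O)OCC)C(C)(C)C[C@H](O)C1 | intermediate
17 | (2E)-5-[(4R)-4-hydroxy-2,6,6-trimethylcyclohex-1-en-1-yl]-3-methylpent-2-en-4-yn-1-ol | CC1=C(C#C/C(C)=C/CO)C(C)(C)C[C@H](O)C1 | intermediate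
18 | (2E)-5-[(4R)-4-hydroxy-2,6,6-trimethylcyclohex-1-en-1-yl]-3-methylpent-2-en-4-ynal | CC1=C(C#C/C(C)=C/C=O)C(C)(C)C[C@H](O)C1 | intermediate
19 | ethyl (2E)-4-bromo-2-methylbut-2-enoate | CCOC(=O)/C(C)=C/CBr | starting material
20 | ethyl (2E)-4-(diethoxyphosphoryl)-2-methylbut-2-enoate | CCOC(=O)/C(C)=C/CP(=O)(OCC)OCC | intermediate
21 | (2E,4E,6E)-2,7-dimethylocta-2,4,6-trienedial | O=C/C(C)=C/C=C/C=C(C)/C=O | starting material
22 | ethyl (2E,4E,6E,8E,10E)-2,6,11-trimethyl-12-oxododeca-2,4,6,8,10-pentaenoate | O=C/C(C)=C/C=C/C=C(C)/C=C/C=C(\C)C(=O)OCC | intermediate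
23 | ethyl (2E,4E,6E,8E,10E)-12-hydroxy-2,6,11-trimethyldodeca-2,4,6,8,10-pentaenoate | OC/C(C)=C/C=C/C=C(C)/C=C/C=C(\C)C(=O)OCC | intermediate
24 | ethyl (2E,4E,6E,8E,10E)-12-bromo-2,6,11-trimethyldodeca-2,4,6,8,10-pentaenoate | BrC/C(C)=C/C=C/C=C(C)/C=C/C=C(\C)C(=O)OCC | intermediate
25 | ethyl (2E,4E,6E,8E,10E)-12-(diethoxyphosphoryl)-2,6,11-trimethyldodeca-2,4,6,8,10-pentaenoate | CCOP(=O)(OCC)C/C(C)=C/C=C/C=C(C)/C=C/C=C(\C)C(=O)OCC | intermediate
26 | ethyl (3R)-3-hydroxy-7,8-didehydro-8'-apo-β-caroten-8'-oate (all-E) | CC1=C(C#C/C(C)=C/C=C/C(C)=C/C=C/C=C(C)/C=C/C=C(\C)C(=O)OCC)C(C)(C)C[C@H](O)C1 | intermediate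
27 | (3R)-7,8-didehydro-8'-apo-β-carotene-3,8'-diol (all-E) | CC1=C(C#C/C(C)=C/C=C/C(C)=C/C=C/C=C(C)/C=C/C=C(\C)CO)C(C)(C)C[C@H](O)C1 | intermediate
28 | (3R)-3-hydroxy-7,8-didehydro-8'-apo-β-caroten-8'-al (all-E) | CC1=C(C#C/C(C)=C/C=C/C(C)=C/C=C/C=C(C)/C=C/C=C(\C)C=O)C(C)(C)C[C@H](O)C1 | target

**Step count**
Total: 18 steps. Longest linear sequence: 13 steps (steps 1–10 and 16–18); the five-step branch to phosphonate 25 (steps 11–15) joins at step 16.

**Steps most likely to fail**

Step 7 (new method). The catalyst may control the aldehyde face well for one enantiomer of 13 and poorly for the other, so that the closure turns into a kinetic resolution or gives eroded enantiopurity. Proton loss may also take place from the C5 methyl group or from C4, which leaves C6 stereogenic and gives isomeric alkenes, and the product alcohol may bind and slow the acid. The fallback uses known chemistry and runs from 13 back to 14. Me2AlCl in CH2Cl2 at −78 °C should close the ring in a conventional Lewis-acid Prins/carbonyl–ene reaction, and brief treatment with p-toluenesulfonic acid should move the double bond into conjugation, giving racemic 4-ethynyl-3,5,5-trimethylcyclohex-3-en-1-ol F1. Lipase-catalysed transesterification (immobilised Candida antarctica lipase B, vinyl acetate, tert-butyl methyl ether) is expected, from the usual enantiopreference of lipases for secondary alcohols, to acylate the R alcohol. This would give (1R)-4-ethynyl-3,5,5-trimethylcyclohex-3-en-1-yl acetate F2 and leave (1S)-4-ethynyl-3,5,5-trimethylcyclohex-3-en-1-ol F3, which is separated. Methanolysis of F2 (K2CO3, MeOH) leads back to 14.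

Step 3. The borane may also add to the isopropenyl group (loss of chemoselectivity between the two alkenes), or the neopentyl-type vinyl group may react too slowly for full conversion. The fallback runs from 6 to 9 and replaces hydroboration by an oxidation that engages only monosubstituted alkenes. Esterification of 6 (MeI, K2CO3, DMF) should give methyl 3,3-dimethyl-2-(prop-1-en-2-yl)pent-4-enoate F4. Aldehyde-selective, nitrite-modified Wacker oxidation [PdCl2(PhCN)2, CuCl2, AgNO2, O2, t-BuOH/MeNO2], steered to the terminal carbon by the adjacent quaternary centre, should give methyl 3,3-dimethyl-5-oxo-2-(prop-1-en-2-yl)pentanoate F5. NaBH4 in MeOH should then give methyl 5-hydroxy-3,3-dimethyl-2-(prop-1-en-2-yl)pentanoate F6, which closes to lactone 9 with a trace of p-toluenesulfonic acid.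

Step 16. E-selectivity at the new C11=C12 bond may be incomplete, the base may isomerise the 9E enynal, or the long, extended anion of 25 may degrade before it adds. The fallback runs from 18 to 26 and grows the chain linearly with short phosphonates whose anions are well behaved. Horner–Wadsworth–Emmons reaction of 18 with the anion of diethyl (3-cyano-2-methylallyl)phosphonate (NaH, THF) should give (2E,4E,6E)-9-[(4R)-4-hydroxy-2,6,6-trimethylcyclohex-1-en-1-yl]-3,7-dimethylnona-2,4,6-trien-8-ynenitrile F7. i-Bu2AlH reduction and hydrolysis should give (2E,4E,6E)-9-[(4R)-4-hydroxy-2,6,6-trimethylcyclohex-1-en-1-yl]-3,7-dimethylnona-2,4,6-trien-8-ynal F8. Olefination of F8 with the anion of 20 should give ethyl (3R)-3-hydroxy-7,8-didehydro-12'-apo-β-caroten-12'-oate F9. i-Bu2AlH then gives (3R)-7,8-didehydro-12'-apo-β-carotene-3,12'-diol F10, and MnO2 gives (3R)-3-hydroxy-7,8-didehydro-12'-apo-β-caroten-12'-al F11. A second olefination of F11 with the anion of 20 arrives at 26.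

**Further compounds**
F1 | step 7 | rac-4-ethynyl-3,5,5-trimethylcyclohex-3-en-1-ol | CC1=C(C#C)C(C)(C)CC(O)C1
F2 | step 7 | (1R)-4-ethynyl-3,5,5-trimethylcyclohex-3-en-1-yl acetate | CC1=C(C#C)C(C)(C)C[C@H](OC(C)=O)C1
F3 | step 7 | (1S)-4-ethynyl-3,5,5-trimethylcyclohex-3-en-1-ol | CC1=C(C#C)C(C)(C)C[C@@H](O)C1
F4 | step 3 | methyl 3,3-dimethyl-2-(prop-1-en-2-yl)pent-4-enoate (racemic) | C=CC(C)(C)C(C(C)=C)C(=O)OC
F5 | step 3 | methyl 3,3-dimethyl-5-oxo-2-(prop-1-en-2-yl)pentanoate (racemic) | O=CCC(C)(C)C(C(C)=C)C(=O)OC
F6 | step 3 | methyl 5-hydroxy-3,3-dimethyl-2-(prop-1-en-2-yl)pentanoate (racemic) | OCCC(C)(C)C(C(C)=C)C(=O)OC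
F7 | step 16 | (2E,4E,6E)-9-[(4R)-4-hydroxy-2,6,6-trimethylcyclohex-1-en-1-yl]-3,7-dimethylnona-2,4,6-trien-8-ynenitrile | CC1=C(C#C/C(C)=C/C=C/C(C)=C/C#N)C(C)(C)C[C@H](O)C1
F8 | step 16 | (2E,4E,6E)-9-[(4R)-4-hydroxy-2,6,6-trimethylcyclohex-1-en-1-yl]-3,7-dimethylnona-2,4,6-trien-8-ynal | CC1=C(C#C/C(C)=C/C=C/C(C)=C/C=O)C(C)(C)C[C@H](O)C1
F9 | step 16 | ethyl (3R)-3-hydroxy-7,8-didehydro-12'-apo-β-caroten-12'-oate (all-E) | CC1=C(C#C/C(C)=C/C=C/C(C)=C/C=C/C=C(\C)C(=O)OCC)C(C)(C)C[C@H](O)C1
F10 | step 16 | (3R)-7,8-didehydro-12'-apo-β-carotene-3,12'-diol (all-E) | CC1=C(C#C/C(C)=C/C=C/C(C)=C/C=C/C=C(\C)CO)C(C)(C)C[C@H](O)C1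
F11 | step 16 | (3R)-3-hydroxy-7,8-didehydro-12'-apo-β-caroten-12'-al (all-E) | CC1=C(C#C/C(C)=C/C=C/C(C)=C/C=C/C=C(\C)C=O)C(C)(C)C[C@H](O)C1
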